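**Plan**
- Retrosynthetic cuts: N1–C2 and C3–Br are cut together in one event (after putting a mesyl group on N1 as activator), then the C3a–C3 aryl–alkyne bond, then C5–Br and C7–Br.
- Enabling feature: the C3 bromine sits on the pyrrole carbon that becomes palladium-bound when N1 adds to the terminus of an ethynyl group attached at C3a of the benzene ring, so the pyrrole ring and the third bromine arrive together.
- Forward order: the benzene ring is bought intact. Bromines go in at the future C5 and C7, the alkyne is attached at the future C3a through the iodide, nitrogen is mesylated, the pyrrole ring (the only ring formed) closes with bromine capture, and the mesyl group is removed.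
- Stereochemistry: the target is planar and achiral with no stereocentre, so only regiochemistry has to be controlled.

Key step: step 5

Remark: the not-isolated organopalladium intermediate of the key step is drawn without its acetonitrile ligands.

**Step 1**
Reactants: 1 2-iodo-5-methoxyaniline
Product: 2 2,4-dibromo-6-iodo-3-methoxyaniline
Conditions: NBS (2.0 equiv), MeCN, 0 °C to rt, dark
Reagents that add atoms: N-bromosuccinimide, O=C1CCC(=O)N1Br
Why: Electrophilic aromatic bromination, in which the two free positions ortho and para to NH2 are each also ortho to OMe and are by far the most activated C–H sites, while the last C–H is meta to both donors, so two equivalents of NBS in the cold should stop at the dibromide and leave the iodide in place.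

**Step 2**
Reactants: 2 2,4-dibromo-6-iodo-3-methoxyaniline; 3 trimethylsilylacetylene
Product: 4 2,4-dibromo-3-methoxy-6-[(trimethylsilyl)ethynyl]aniline
Conditions: PdCl2(PPh3)2 (2 mol%), CuI (4 mol%), Et3N, THF, rt
Reagents that add atoms: trimethylsilylacetylene (3), C#C[Si](C)(C)C
Why: Sonogashira coupling, in which zerovalent palladium inserts into the C–I bond far faster than into either C–Br bond at room temperature, the free ortho-amino group is tolerated, and the silyl cap blocks alkyne homocoupling and double arylation.

**Step 3**
Reactants: 4 2,4-dibromo-3-methoxy-6-[(trimethylsilyl)ethynyl]aniline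
Product: 5 2,4-dibromo-6-ethynyl-3-methoxyaniline
Conditions: K2CO3 (cat.), MeOH/THF, rt
Reagents that add atoms: none
Why: Base-catalysed methanolysis of the C(sp)–Si bond (protodesilylation) is routine for aryl trimethylsilylalkynes and should touch neither the aryl bromides nor the free aniline.

**Step 4**
Reactants: 5 2,4-dibromo-6-ethynyl-3-methoxyaniline; 6 methanesulfonyl chloride
Product: 7 N-(2,4-dibromo-6-ethynyl-3-methoxyphenyl)methanesulfonamide
Conditions: MsCl (1.2 equiv), pyridine, 0 °C to rt
Reagents that add atoms: methanesulfonyl chloride (6), CS(=O)(=O)Cl
Why: N-Sulfonylation of an aniline through the sulfonylpyridinium electrophile, which avoids the sulfene pathway that leads to double sulfonylation and installs the acidic N–H nucleophile that the ring closure needs.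

**Step 5**
Reactants: 7 N-(2,4-dibromo-6-ethynyl-3-methoxyphenyl)methanesulfonamide
Product: 9 3,5,7-tribromo-6-methoxy-1-(methylsulfonyl)-1H-indole, via indol-3-ylpalladium bromide 8 (not isolated)
Conditions: PdBr2 (5 mol%), CuBr2 (2.5 equiv), dry MeCN, rt to 50 °C, N2, no base
Reagents that add atoms: CuBr2, Br[Cu]Br
Why: PdBr2 binds the alkyne of 7 as a π-acid, the sulfonamide nitrogen attacks the terminal alkyne carbon anti to the metal with loss of HBr to give the C3-palladated indole 8, and CuBr2 (two equivalents per turnover) then converts the C3–Pd bond into C3–Br, returning PdBr2 and leaving CuBr. The closest known reaction type is the PdX2/CuX2 aminopalladation–halogenation of N-sulfonyl and N-acyl 2-alkynylanilines to 3-haloindoles, and cyclisation–bromination by CuBr2 alone is a background path that leads to the same product. The pyrrole ring closes in the 5-endo-dig mode, forming N1–C2, and C3–Br follows on the carbon that carried the metal. No stereocentre is formed. The step needs bromine at C3 and not at C2, which is secured because the only other closure would be a four-membered exo ring, so nitrogen must take the terminal carbon and the metal the internal one. It also needs the two aryl C–Br bonds and the alkyne C–H to stay intact, which is secured because palladium stays divalent under excess CuBr2 (no zerovalent palladium builds up to insert into C–Br) and because the base-free, HBr-releasing medium disfavours copper acetylide formation and Eglinton-type dimerisation.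

**Step 6**
Reactants: 9 3,5,7-tribromo-6-methoxy-1-(methylsulfonyl)-1H-indole
Product: 10 3,5,7-tribromo-6-methoxy-1H-indole
Conditions: NaOH (2 M aq), 1,4-dioxane, 60 °C; then aq NH4Cl, work-up neutral and shielded from light
Reagents that add atoms: none
Why: Hydrolytic N–S cleavage of an N-sulfonylindole by hydroxide attack at sulfur, eased by the three bromines (a good indolide leaving group) and by the strain between the N-mesyl group and the C7 bromine, with hydroxide chosen over methoxide so that the sulfonyl group leaves as methanesulfonate and no methylating ester is formed.

**Compound list**
1 | 2-iodo-5-methoxyaniline | COc1ccc(I)c(N)c1 | starting material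
2 | 2,4-dibromo-6-iodo-3-methoxyaniline | COc1c(Br)cc(I)c(N)c1Br | intermediate
3 | trimethylsilylacetylene | C#C[Si](C)(C)C | starting material
4 | 2,4-dibromo-3-methoxy-6-[(trimethylsilyl)ethynyl]aniline | COc1c(Br)cc(C#C[Si](C)(C)C)c(N)c1Br | intermediate
5 | 2,4-dibromo-6-ethynyl-3-methoxyaniline | COc1c(Br)cc(C#C)c(N)c1Br | intermediate
6 | methanesulfonyl chloride | CS(=O)(=O)Cl | starting material
7 | N-(2,4-dibromo-6-ethynyl-3-methoxyphenyl)methanesulfonamide | C#Cc1cc(Br)c(OC)c(Br)c1NS(C)(=O)=O | intermediate
8 | bromo[5,7-dibromo-6-methoxy-1-(methylsulfonyl)-1H-indol-3-yl]palladium | COc1c(Br)cc2c([Pd]Br)cn(S(C)(=O)=O)c2c1Br | intermediate (not isolated)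
9 | 3,5,7-tribromo-6-methoxy-1-(methylsulfonyl)-1H-indole | COc1c(Br)cc2c(Br)cn(S(C)(=O)=O)c2c1Br | intermediate
10 | 3,5,7-tribromo-6-methoxy-1H-indole | COc1c(Br)cc2c(Br)c[nH]c2c1Br | target

Total step count: 6
Longest linear sequence: 6 steps (1 to 10)

**Steps most likely to fail**

1. Step 5. The terminal alkyne may be brominated directly by CuBr2 or dimerise oxidatively before nitrogen adds. The C3–palladium bond may also be protonated by the HBr formed before bromine is transferred, leaving C3 unsubstituted. The fallback separates ring closure from bromination. Starting from 7, catalytic Cu(OAc)2 in 1,2-dichloroethane at reflux (copper-catalysed cyclisation of 2-ethynyl sulfonanilides, no halide oxidant present) should give 5,7-dibromo-6-methoxy-1-(methylsulfonyl)-1H-indole F1. Its most nucleophilic free position, C3, is then brominated with Br2 in CH2Cl2 at 0 °C, as is established for N-sulfonylindoles, and the route is rejoined at 9.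

2. Step 4. The aniline is weakly nucleophilic and flanked by two ortho substituents, so sulfonylation may stall, and forcing it may lead to over-sulfonylation at nitrogen. The fallback drives the reaction deliberately to the imide. Starting from 5, excess MsCl with Et3N in CH2Cl2 at 0 °C (sulfene pathway, a much stronger electrophile) should give N-(2,4-dibromo-6-ethynyl-3-methoxyphenyl)-N-(methylsulfonyl)methanesulfonamide F2. One mesyl group is then removed with aqueous NaOH in THF at room temperature; the resulting sulfonamide anion resists further attack, and the route is rejoined at 7.

3. Step 1. The iodine-bearing carbon is ortho to NH2 and para to OMe, so ipso attack with loss of iodine may compete, and the free aniline may be oxidised by NBS. The fallback reverses the order of halogenation and coupling. Starting from 1, Sonogashira coupling with 3 under the conditions of step 2 should give 5-methoxy-2-[(trimethylsilyl)ethynyl]aniline F3, which has no C–I bond left. Dibromination with NBS (2.0 equiv, MeCN, 0 °C) at the two positions activated by both NH2 and OMe then follows; the silyl-capped alkyne is not expected to react with NBS in the absence of AgNO3, and the route is rejoined at 4.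

**Further compounds**
F1 | step 5 | 5,7-dibromo-6-methoxy-1-(methylsulfonyl)-1H-indole | COc1c(Br)cc2ccn(S(C)(=O)=O)c2c1Br
F2 | step 4 | N-(2,4-dibromo-6-ethynyl-3-methoxyphenyl)-N-(methylsulfonyl)methanesulfonamide | C#Cc1cc(Br)c(OC)c(Br)c1N(S(C)(=O)=O)S(C)(=O)=O
F3 | step 1 | 5-methoxy-2-[(trimethylsilyl)ethynyl]aniline | COc1ccc(C#C[Si](C)(C)C)c(N)c1
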